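## Retrosynthetic overview

1. Rings: A is the central benzene, B the pyran, C the cyclopentane, D the gem-dimethylcyclobutane and E the catechol. The enabling feature is that the four carbons of ring D are two alkenes sitting on the neighbouring carbons C5 and C6 of ring A. The aryl-bearing CH and the benzylic ring-fusion CH are a stilbene C=C. The other ring-fusion CH and CMe2 are a prenyl C=C. Together they form a 1,6-diene.
2. Before ring D exists, the catechol-bearing carbon is the unhindered terminal carbon of a C5 vinyl group. The ring E–CH bond is therefore cut as a Mizoroki–Heck arylation. In the same flask the new stilbene is photosensitised and closes ring C (5-exo) and then ring D ([2+2]).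
3. The chromene C3=C4 alkene is carried as an (S)-C4 silyl ether. This group hides a second styrene chromophore, relays absolute configuration to the three new centres, and leaves at the end by E1 elimination.
4. The precursor comes from phloroglucinol. Chromanone ring B is made first. The C6 prenyl group is delivered from the C5 phenol by a Claisen O-to-C transfer, and the same phenol then becomes the triflate that is exchanged for vinyl.
5. Ring order: A (bought), then B (step 1), then C and D (both in step 11). Ring E is bought. The chromene alkene is unveiled last.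

Key step: step 11

Remark: chroman numbering (O1, C2, C3, C4, C4a, C5–C8, C8a) is used for rings A/B of every compound. TBS = tert-butyldimethylsilyl; prenyl = 3-methylbut-2-en-1-yl.

## Route

Step 1
Reactants: 1 phloroglucinol; 2 3-methylbut-2-enoic acid
Product: 4 5,7-dihydroxy-2,2-dimethylchroman-4-one, via acylphloroglucinol enone 3 (not isolated)
Conditions: P2O5, MeSO3H, 70 °C
Reagents that add atoms: none
Why: Friedel–Crafts acylation of the threefold symmetric, electron-rich arene (no regioisomers possible) gives enone 3, which closes ring B by intramolecular oxa-Michael addition, the standard entry to 2,2-dimethylchroman-4-ones.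

Step 2
Reactants: 4 5,7-dihydroxy-2,2-dimethylchroman-4-one
Product: 5 5-hydroxy-7-methoxy-2,2-dimethylchroman-4-one
Conditions: MeI (1.05 equiv), K2CO3, acetone, rt
Reagents that add atoms: iodomethane, CI
Why: Williamson ether synthesis in which the C5 phenol is held back by its hydrogen bond to the C4 carbonyl, so that one equivalent of MeI should alkylate only the more acidic free C7 phenol.

Step 3
Reactants: 6 2-methylbut-3-en-2-ol
Product: 8 tert-butyl (2-methylbut-3-en-2-yl) carbonate, via lithium alkoxide 7 (not isolated)
Conditions: n-BuLi, THF, −78 °C; then Boc2O, −78 °C to rt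
Reagents that add atoms: di-tert-butyl dicarbonate, CC(C)(C)OC(=O)OC(=O)OC(C)(C)C
Why: O-Acylation of the tertiary lithium alkoxide 7 by Boc2O gives the mixed carbonate that palladium can ionise in the next step.

Step 4
Reactants: 5 5-hydroxy-7-methoxy-2,2-dimethylchroman-4-one; 8 tert-butyl (2-methylbut-3-en-2-yl) carbonate
Product: 9 7-methoxy-2,2-dimethyl-5-[(2-methylbut-3-en-2-yl)oxy]chroman-4-one
Conditions: Pd(PPh3)4 (5 mol %), THF, 0 °C
Reagents that add atoms: none
Why: Tsuji–Trost O-allylation: zerovalent palladium ionises 8 with loss of CO2, the released tert-butoxide deprotonates the phenol, and under kinetic control at low temperature the phenoxide attacks the more substituted allyl terminus to give the tertiary ether.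

Step 5
Reactants: 9 7-methoxy-2,2-dimethyl-5-[(2-methylbut-3-en-2-yl)oxy]chroman-4-one
Product: 11 5-hydroxy-7-methoxy-2,2-dimethyl-6-prenylchroman-4-one, via ortho-dienone 10 (not isolated)
Conditions: Eu(fod)3 (10 mol %), PhMe, 80 °C
Reagents that add atoms: none
Why: Aromatic Claisen rearrangement ([3,3]-sigmatropic), accelerated by chelation of Eu(fod)3 between the ether oxygen and the C4 carbonyl: C6 is the only free ortho position, allyl inversion turns the 1,1-dimethylallyl group into a normal prenyl group, and dienone 10 rearomatises by tautomerisation.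

Step 6
Reactants: 11 5-hydroxy-7-methoxy-2,2-dimethyl-6-prenylchroman-4-one
Product: 12 7-methoxy-2,2-dimethyl-4-oxo-6-prenylchroman-5-yl trifluoromethanesulfonate
Conditions: Tf2O, pyridine, CH2Cl2, 0 °C
Reagents that add atoms: trifluoromethanesulfonic anhydride, O=S(=O)(OS(=O)(=O)C(F)(F)F)C(F)(F)F
Why: Sulfonylation of the phenol; the oxygen that delivered the prenyl group becomes the leaving group, activated for oxidative addition by the ortho carbonyl.

Step 7
Reactants: 12 7-methoxy-2,2-dimethyl-4-oxo-6-prenylchroman-5-yl trifluoromethanesulfonate; 13 tributyl(vinyl)stannane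
Product: 14 7-methoxy-2,2-dimethyl-6-prenyl-5-vinylchroman-4-one
Conditions: PdCl2(PPh3)2 (5 mol %), LiCl (3 equiv), DMF, 90 °C
Reagents that add atoms: none
Why: Stille coupling of an aryl triflate (LiCl variant) under neutral conditions, which spares the triflate from hydrolysis and leaves the ketone and the prenyl alkene untouched.

Step 8
Reactants: 14 7-methoxy-2,2-dimethyl-6-prenyl-5-vinylchroman-4-one
Product: 15 (S)-7-methoxy-2,2-dimethyl-6-prenyl-5-vinylchroman-4-ol
Conditions: RuCl(p-cymene)[(S,S)-TsDPEN] (2 mol %), HCO2Na (5 equiv), H2O/MeOH 1:1, 40 °C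
Reagents that add atoms: none
Why: Noyori–Ikariya asymmetric transfer hydrogenation: the (S,S) catalyst places the aryl side of the ketone under its arene ligand and should deliver hydride to the face that gives the (S)-benzylic alcohol, as for chroman-4-one itself, while the non-acidic formate medium avoids ionisation of the activated alcohol and the alkenes are not reduced.

Step 9
Reactants: 15 (S)-7-methoxy-2,2-dimethyl-6-prenyl-5-vinylchroman-4-ol
Product: 16 (S)-4-(tert-butyldimethylsilyloxy)-7-methoxy-2,2-dimethyl-6-prenyl-5-vinylchroman
Conditions: TBSOTf, 2,6-lutidine, CH2Cl2, −78 to 0 °C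
Reagents that add atoms: tert-butyldimethylsilyl trifluoromethanesulfonate, CC(C)(C)[Si](C)(C)OS(=O)(=O)C(F)(F)F
Why: Silyl ether formation under buffered, cold conditions keeps the ionisable benzylic C–O bond and its configuration intact and installs the bulky group that will steer step 11.

Step 10
Reactants: 17 4-bromocatechol
Product: 18 4-bromo-1,2-bis(tert-butyldimethylsilyloxy)benzene
Conditions: TBSCl (2.3 equiv), imidazole, DMF, rt
Reagents that add atoms: tert-butyldimethylsilyl chloride, CC(C)(C)[Si](C)(C)Cl
Why: Standard silylation of both phenols; the silyl ethers tolerate the amine base of step 11 and leave with fluoride at the end.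

Step 11
Reactants: 16 (S)-4-(tert-butyldimethylsilyloxy)-7-methoxy-2,2-dimethyl-6-prenyl-5-vinylchroman; 18 4-bromo-1,2-bis(tert-butyldimethylsilyloxy)benzene
Product: 21 tris-TBS pentacycle (C4 S; ring-fusion CH on ring A R; ring-fusion CH next to CH2 S; aryl-bearing CH S; aryl on the convex face; ring D anti to the C4 oxygen), via (E)-stilbene 19 (not isolated), via (Z)-stilbene 20 (not isolated)
Conditions: Pd(P(t-Bu)3)2 (5 mol %), Cy2NMe (1.05 equiv), Ir[dF(CF3)ppy]2(dtbbpy)PF6 (1 mol %), 1,4-dioxane (0.05 M), argon, 40 °C, dark; then 450 nm LEDs, 25 °C, same flask, nothing added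
Reagents that add atoms: none
Why: Proposed new method: a Mizoroki–Heck arylation and a visible-light energy-transfer [2+2] photocycloaddition, each well known alone (mild Heck coupling of aryl bromides with Pd(P(t-Bu)3)2/Cy2NMe; sensitised closure of styrenes tethered to a prenyl group to 6-aryl-7,7-dimethylbicyclo[3.2.0]heptanes), are run as a relay from a single charge of reagents, which together with the stereochemical relay from C4 has no direct precedent. In the dark, zerovalent palladium inserts into the C–Br bond of 18, the aryl group migrates to the unhindered terminal vinyl carbon of 16 (the trisubstituted prenyl alkene does not insert) and β-hydride elimination gives 19, so the aryl–carbon bond is made while that carbon is still sp2 and has no quaternary neighbour. The same bond creates the triplet antenna, a planar 3,4-bis(silyloxy)styrene: once the LEDs are on, the stilbene (about 0.05 M) outcompetes the few mM of left-over amine and phosphine for the excited iridium complex by Dexter energy transfer, 19 and 20 interconvert through one common twisted triplet, and the alkene-free product 21 is no longer sensitised. Because both ortho positions next to C5 are substituted, the ring-A-side carbon of the triplet is twisted out of benzylic conjugation and behaves like an alkyl radical, so it closes ring C by 5-exo-trig attack on the CH end of the prenyl alkene (rule of five), and after intersystem crossing the 1,4-diradical (tertiary carbon plus ring-E-stabilised benzylic carbon) closes ring D by radical recombination. The two ring-fusion centres can only be cis in the bicyclo[3.2.0] frame (a trans diradical cleaves back to 19/20), their absolute sense is set by the (S)-C4 silyl ether, which stands pseudoaxial next to C5 and pushes the styryl carbon and with it ring D to the opposite face of ring A, and the aryl-bearing centre is set at the freely rotating diradical, which puts ring E on the convex face trans to ring A from either alkene geometry. The selectivities needed are vinyl over prenyl in the coupling, straight over crossed cycloaddition and one face of ring A; they are secured by the alkene substitution, by the 1,6-diene spacing through C5–C6 and by the C4 stereocentre, whose minor-face product would be a separable diastereomer and not an enantiomer.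

Step 12
Reactants: 21 tris-TBS pentacycle
Product: 22 bis-TBS ether of the target (2,2-dimethylchromene restored)
Conditions: p-TsOH·H2O (10 mol %), PhMe, 60 °C
Reagents that add atoms: none
Why: Acid-catalysed E1 elimination: the C4–O bond ionises easily because the cation is stabilised by O1 (ortho) and the C7 methoxy group (para), only C3 carries a β-hydrogen so a single alkene (the chromene) can form, the aryl silyl ethers survive catalytic acid, and the auxiliary stereocentre is erased.

Step 13
Reactants: 22 bis-TBS ether of the target
Product: 23 target CNP0207533.1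
Conditions: Bu4NF (2.2 equiv), AcOH (2.2 equiv), THF, 0 °C, argon
Reagents that add atoms: none
Why: Fluoride-induced cleavage of the two aryl silyl ethers, buffered with AcOH and run under argon so that the catechol is never exposed as an oxidisable catecholate; chromene, methyl ether and the three stereocentres are untouched.

## Compound list

1 | phloroglucinol | Oc1cc(O)cc(O)c1 | starting material
2 | 3-methylbut-2-enoic acid | CC(C)=CC(=O)O | starting material
3 | 3-methyl-1-(2,4,6-trihydroxyphenyl)but-2-en-1-one (not isolated) | CC(C)=CC(=O)c1c(O)cc(O)cc1O | intermediate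
4 | 5,7-dihydroxy-2,2-dimethylchroman-4-one | Oc1cc2c(c(O)c1)C(=O)CC(C)(C)O2 | intermediate
5 | 5-hydroxy-7-methoxy-2,2-dimethylchroman-4-one | COc1cc2c(c(O)c1)C(=O)CC(C)(C)O2 | intermediate
6 | 2-methylbut-3-en-2-ol | CC(C)(O)C=C | starting material
7 | lithium 2-methylbut-3-en-2-olate (not isolated) | [Li+].[O-]C(C)(C)C=C | intermediate
8 | tert-butyl (2-methylbut-3-en-2-yl) carbonate | CC(C)(C)OC(=O)OC(C)(C)C=C | intermediate
9 | 7-methoxy-2,2-dimethyl-5-[(2-methylbut-3-en-2-yl)oxy]chroman-4-one | COc1cc2c(c(OC(C)(C)C=C)c1)C(=O)CC(C)(C)O2 | intermediate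
10 | ortho-dienone, the 6H-keto tautomer of 11 (not isolated) | COC1=CC2=C(C(=O)C1CC=C(C)C)C(=O)CC(C)(C)O2 | intermediate
11 | 5-hydroxy-7-methoxy-2,2-dimethyl-6-(3-methylbut-2-en-1-yl)chroman-4-one | COc1cc2c(c(O)c1CC=C(C)C)C(=O)CC(C)(C)O2 | intermediate
12 | 7-methoxy-2,2-dimethyl-6-(3-methylbut-2-en-1-yl)-4-oxochroman-5-yl trifluoromethanesulfonate | COc1cc2c(c(OS(=O)(=O)C(F)(F)F)c1CC=C(C)C)C(=O)CC(C)(C)O2 | intermediate
13 | tributyl(vinyl)stannane | C=C[Sn](CCCC)(CCCC)CCCC | starting material
14 | 7-methoxy-2,2-dimethyl-6-(3-methylbut-2-en-1-yl)-5-vinylchroman-4-one | COc1cc2c(c(C=C)c1CC=C(C)C)C(=O)CC(C)(C)O2 | intermediate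
15 | (S)-7-methoxy-2,2-dimethyl-6-(3-methylbut-2-en-1-yl)-5-vinylchroman-4-ol | COc1cc2c(c(C=C)c1CC=C(C)C)[C@@H](O)CC(C)(C)O2 | intermediate
16 | (S)-4-(tert-butyldimethylsilyloxy)-7-methoxy-2,2-dimethyl-6-(3-methylbut-2-en-1-yl)-5-vinylchroman | COc1cc2c(c(C=C)c1CC=C(C)C)[C@@H](O[Si](C)(C)C(C)(C)C)CC(C)(C)O2 | intermediate
17 | 4-bromocatechol | Oc1ccc(Br)cc1O | starting material
18 | 4-bromo-1,2-bis(tert-butyldimethylsilyloxy)benzene | CC(C)(C)[Si](C)(C)Oc1ccc(Br)cc1O[Si](C)(C)C(C)(C)C | intermediate
19 | (S,E)-5-[3,4-bis(TBSO)styryl]-4-(TBSO)-7-methoxy-2,2-dimethyl-6-prenylchroman (not isolated) | COc1cc2c(c(/C=C/c3ccc(O[Si](C)(C)C(C)(C)C)c(O[Si](C)(C)C(C)(C)C)c3)c1CC=C(C)C)[C@@H](O[Si](C)(C)C(C)(C)C)CC(C)(C)O2 | intermediate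
20 | (S,Z) isomer of 19 (not isolated) | COc1cc2c(c(/C=C\c3ccc(O[Si](C)(C)C(C)(C)C)c(O[Si](C)(C)C(C)(C)C)c3)c1CC=C(C)C)[C@@H](O[Si](C)(C)C(C)(C)C)CC(C)(C)O2 | intermediate
21 | tris-TBS pentacycle: (4S)-4-(TBSO)-7-methoxy-2,2-dimethylchroman fused at C5–C6 to a cis-bicyclo[3.2.0] unit C5–CH(R)–CH(S)[3,4-bis(TBSO)phenyl]–CMe2–CH(S)–CH2–C6, aryl on the convex face, ring D anti to the C4 oxygen | COc1cc2c(c3c1C[C@H]1[C@@H]3[C@H](c3ccc(O[Si](C)(C)C(C)(C)C)c(O[Si](C)(C)C(C)(C)C)c3)C1(C)C)[C@@H](O[Si](C)(C)C(C)(C)C)CC(C)(C)O2 | intermediate
22 | bis-TBS ether of the target (chromene present, same three stereocentres) | COc1cc2c(c3c1C[C@H]1[C@@H]3[C@H](c3ccc(O[Si](C)(C)C(C)(C)C)c(O[Si](C)(C)C(C)(C)C)c3)C1(C)C)C=CC(C)(C)O2 | intermediate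
23 | CNP0207533.1 (aryl-bearing CH S, ring-fusion CH on ring A R, ring-fusion CH next to CH2 S) | COc1cc2c(c3c1C[C@H]1[C@@H]3[C@H](c3ccc(O)c(O)c3)C1(C)C)C=CC(C)(C)O2 | target

## Step count and risks

Total step count: 13. Longest linear sequence: 11 steps (1, 2, 4, 5, 6, 7, 8, 9, 11, 12, 13).

**Risk 1, step 11.**
- What may go wrong: slow insertion of the arylpalladium species into a vinyl group flanked by two ortho substituents; quenching of the excited sensitiser by what the coupling leaves behind; or a weak facial bias in the first ring closure.
- Fallback (known chemistry): the two events are taken apart and the aryl–carbon bond is made earlier. It sets out from ketone 14, whose flat C4 carbonyl leaves the vinyl group more open and which tolerates a classical thermal Mizoroki–Heck reaction with 18 (Pd(OAc)2, P(o-tol)3, Et3N, MeCN, 90 °C). This gives the stilbene ketone F1.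
- The transfer hydrogenation of step 8 then gives the (S)-stilbene alcohol F2, and the silylation of step 9 gives 19, now isolated and purified.
- Compound 19 alone is irradiated at 450 nm with Ir[dF(CF3)ppy]2(dtbbpy)PF6 in DMSO, the known sensitised styrene [2+2]. The route is rejoined at 21.
- A minor-face cycloadduct is a diastereomer of 21 and is removed by chromatography.

**Risk 2, step 4.**
- What may go wrong: sluggish alkylation of the hydrogen-bonded phenol; or re-ionisation of the tertiary ether by palladium with drift to the linear O-prenyl ether, which would deliver a reverse prenyl group in step 5.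
- Fallback (carbon–carbon coupling instead of O-to-C transfer): it sets out from 5. The free C5 phenol directs electrophilic iodination (BnMe3N·ICl2, CaCO3, CH2Cl2/MeOH, rt) to its ortho position C6 and gives 5-hydroxy-6-iodo-7-methoxy-2,2-dimethylchroman-4-one F3.
- An alpha-selective Suzuki–Miyaura coupling with prenylboronic acid pinacol ester (PdCl2(dppf), K2CO3, DMF/H2O, 80 °C) comes back to the route at 11. Steps 3 to 5 are then not needed.

**Risk 3, step 8.**
- What may go wrong: slow or poorly face-selective hydride transfer to an electron-rich ketone that is hindered by the peri vinyl group.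
- Fallback (resolution instead of asymmetric reduction): it sets out from 14. NaBH4 in MeOH at 0 °C gives the racemic chroman-4-ol F4.
- Enzymatic kinetic resolution (immobilised Candida antarctica lipase B, vinyl acetate, MTBE, 30 °C) should acylate the (R)-enantiomer to the (R)-chroman-4-yl acetate F5. The unreacted (S)-alcohol is separated by chromatography, which comes back to the route at 15.

Further compounds
F1 | step 11 | (E)-5-[3,4-bis(tert-butyldimethylsilyloxy)styryl]-7-methoxy-2,2-dimethyl-6-(3-methylbut-2-en-1-yl)chroman-4-one | COc1cc2c(c(/C=C/c3ccc(O[Si](C)(C)C(C)(C)C)c(O[Si](C)(C)C(C)(C)C)c3)c1CC=C(C)C)C(=O)CC(C)(C)O2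
F2 | step 11 | (S,E)-5-[3,4-bis(tert-butyldimethylsilyloxy)styryl]-7-methoxy-2,2-dimethyl-6-(3-methylbut-2-en-1-yl)chroman-4-ol | COc1cc2c(c(/C=C/c3ccc(O[Si](C)(C)C(C)(C)C)c(O[Si](C)(C)C(C)(C)C)c3)c1CC=C(C)C)[C@@H](O)CC(C)(C)O2
F3 | step 4 | 5-hydroxy-6-iodo-7-methoxy-2,2-dimethylchroman-4-one | COc1cc2c(c(O)c1I)C(=O)CC(C)(C)O2
F4 | step 8 | racemic 7-methoxy-2,2-dimethyl-6-(3-methylbut-2-en-1-yl)-5-vinylchroman-4-ol | COc1cc2c(c(C=C)c1CC=C(C)C)C(O)CC(C)(C)O2
F5 | step 8 | (R)-7-methoxy-2,2-dimethyl-6-(3-methylbut-2-en-1-yl)-5-vinylchroman-4-yl acetate | COc1cc2c(c(C=C)c1CC=C(C)C)[C@H](OC(C)=O)CC(C)(C)O2
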